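**Plan**

1. Retrosynthesis: the carbocycle is opened at C5–C6 (retro-6π electrocyclisation) to a dienylketene. The ketene (C6=C7) goes back by a Wolff rearrangement to a diazomethyl ketone on C7a, that is to a 4,5-dihydrofuran-2-carboxylic ester plus diazomethane (C7).
2. The (Z)-enol ether C4=C5(OMe) comes from a C5 ketone (enolate O-methylation), the ketone from an alkyne C4≡C5 joined to C3a by Sonogashira coupling of an enol triflate. O1–C7a comes from a rhodium carbenoid O–H insertion and C2–C3 from an anti-aldol reaction of 3,4,5-trimethoxybenzaldehyde.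
3. Forward order: aryl ring (bought) → aldol chain → oxolane ring (step 5) → dienyl side chain and diazo ketone → carbocycle closed last (step 12).
4. Stereochemistry: C2 and C3 (trans) come from the auxiliary-controlled anti-aldol; C5 is set in the disrotatory ring closure by the (Z)-enol ether geometry together with the helical sense imposed by the C3 methyl group.
5. Enabling feature: the ring C3a–C4–C5–C6–C7–C7a is a linearly conjugated cyclohexa-2,4-dienone (C6=O, C7=C7a, C3a=C4) whose only sp3 atom, quaternary C5 (OMe, allyl), sits next to the carbonyl. It is the valence isomer of a dienylketene whose cis geometry is fixed by the ring-fusion bond C7a=C3a of the dihydrofuran, and the quaternary C5 blocks aromatisation.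

Key step: step 12

Remark: the Mg-catalysed anti-aldol of the (S)-benzyl imide is assumed to follow the chelated-enolate model (attack anti to benzyl) and give the (2R,3S) adduct; if the sense proved opposite, the (R)-auxiliary would be used.

**Route**

Step 1
Reactants: 1 (4S)-4-benzyl-3-propanoyl-1,3-oxazolidin-2-one; 2 3,4,5-trimethoxybenzaldehyde
Product: 4 (4S)-4-benzyl-3-[(2R,3S)-3-hydroxy-2-methyl-3-(3,4,5-trimethoxyphenyl)propanoyl]-1,3-oxazolidin-2-one, via trimethylsilyl ether 3 (not isolated)
Conditions: MgCl2 (10 mol %), Et3N, TMSCl, EtOAc, 23 °C; then TFA (cat.), MeOH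
Reagents that add atoms: none
Why: Evans MgCl2-catalysed direct anti-aldol (soft enolisation, silyl trapping for turnover), in which the chelated Z-enolate should be attacked on the face away from the benzyl group, setting the α-carbon (R) and, anti to it, the carbinol carbon (S); non-enolisable electron-rich aryl aldehydes are good partners.

Step 2
Reactants: 4
Product: 5 (2R,3S)-3-hydroxy-N-methoxy-N,2-dimethyl-3-(3,4,5-trimethoxyphenyl)propanamide
Conditions: MeNH(OMe)·HCl, AlMe3, CH2Cl2, −20 → 0 °C; 1 M HCl work-up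
Reagents that add atoms: N,O-dimethylhydroxylamine hydrochloride (CNOC.Cl)
Why: Weinreb amide formation by aminolysis of the imide with the aluminium amide, assisted by the free β-hydroxyl group, should release the auxiliary without touching either stereocentre.

Step 3
Reactants: 5
Product: 6 ethyl (4R,5S)-5-hydroxy-4-methyl-3-oxo-5-(3,4,5-trimethoxyphenyl)pentanoate
Conditions: EtOAc, LiHMDS (3.5 equiv), THF, −78 °C; then 5, −78 → −40 °C; quench 1 M HCl
Reagents that add atoms: ethyl acetate (CCOC(C)=O)
Why: Crossed Claisen condensation on a Weinreb amide, where the ester enolate adds once because the chelated tetrahedral adduct holds until the quench, and the excess base covers the free hydroxyl and the acidic product.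

Step 4
Reactants: 6
Product: 7 ethyl (4R,5S)-2-diazo-5-hydroxy-4-methyl-3-oxo-5-(3,4,5-trimethoxyphenyl)pentanoate
Conditions: 4-acetamidobenzenesulfonyl azide, Et3N, MeCN, 0 → 23 °C
Reagents that add atoms: 4-acetamidobenzenesulfonyl azide (CC(=O)Nc1ccc(cc1)S(=O)(=O)N=[N+]=[N-])
Why: Regitz diazo transfer to the doubly activated methylene under amine base is mild enough to leave the β-hydroxy ketone (retro-aldol) untouched.

Step 5
Reactants: 7
Product: 8 ethyl (4R,5S)-4-methyl-3-oxo-5-(3,4,5-trimethoxyphenyl)oxolane-2-carboxylate (C2 epimers and enol)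
Conditions: Rh2(OAc)4 (1 mol %), CH2Cl2, 23 °C
Reagents that add atoms: none
Why: Intramolecular O–H insertion of the rhodium carbenoid closes the five-membered oxolane faster than aromatic C–H insertion; C4 and C5 are untouched and the new C2 centre is erased in step 6.

Step 6
Reactants: 8
Product: 9 ethyl (4R,5S)-4-methyl-5-(3,4,5-trimethoxyphenyl)-3-{[(trifluoromethyl)sulfonyl]oxy}-4,5-dihydrofuran-2-carboxylate
Conditions: i-Pr2NEt, Tf2O, CH2Cl2, −78 °C
Reagents that add atoms: trifluoromethanesulfonic anhydride (FC(F)(F)S(=O)(=O)OS(=O)(=O)C(F)(F)F)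
Why: Enolisation of the cyclic β-keto ester between the two carbonyl groups followed by O-triflation should give the vinyl triflate regiospecifically, with the more stable trans 4-methyl/5-aryl arrangement retained.

Step 7
Reactants: 9; 10 pent-1-en-4-yne
Product: 11 ethyl (4S,5S)-4-methyl-3-(pent-4-en-1-yn-1-yl)-5-(3,4,5-trimethoxyphenyl)-4,5-dihydrofuran-2-carboxylate
Conditions: Pd(PPh3)2Cl2 (3 mol %), CuI (5 mol %), Et3N, THF, 23 °C
Reagents that add atoms: none
Why: Sonogashira coupling of an electron-poor vinyl triflate with a terminal alkyne runs at room temperature, where the amine base should not isomerise the skipped enyne.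

Step 8
Reactants: 11
Product: 13 ethyl (4S,5S)-4-methyl-3-(2-oxopent-4-en-1-yl)-5-(3,4,5-trimethoxyphenyl)-4,5-dihydrofuran-2-carboxylate, via dienamine 12 (not isolated)
Conditions: pyrrolidine, EtOH, 40 °C; then 1 M aq. HCl, THF, 0 °C
Reagents that add atoms: water (O)
Why: Conjugate (1,6) addition of the secondary amine to the alkyne terminus of the 2-en-4-ynoate should put nitrogen on C5 only, and mild acid hydrolysis of this vinylogous carbamate unmasks the ketone, which amounts to a regiodefined hydration of the alkyne.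

Step 9
Reactants: 13
Product: 15 ethyl (4S,5S)-3-[(1Z)-2-methoxypenta-1,4-dien-1-yl]-4-methyl-5-(3,4,5-trimethoxyphenyl)-4,5-dihydrofuran-2-carboxylate, via potassium dienolate 14 (not isolated)
Conditions: KHMDS, 18-crown-6, THF, −78 °C; then MeOTf, −78 → −40 °C
Reagents that add atoms: methyl trifluoromethanesulfonate (COS(=O)(=O)C(F)(F)F)
Why: O-Methylation of a delocalised potassium dienolate with a hard electrophile under ion-pair-separating conditions; the doubly activated C4–H is removed, the dienolate should prefer O⁻ rather than the allyl group cis to the fully substituted ring carbon (allylic strain), and methylation on oxygen fixes this as the (Z)-enol ether.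

Step 10
Reactants: 15
Product: 16 (4S,5S)-3-[(1Z)-2-methoxypenta-1,4-dien-1-yl]-4-methyl-5-(3,4,5-trimethoxyphenyl)-4,5-dihydrofuran-2-carboxylic acid
Conditions: LiOH, THF–H2O, 40 °C; then 1 M HCl to pH 4, 0 °C
Reagents that add atoms: lithium hydroxide ([Li+].[OH-])
Why: Saponification of the ethyl ester leaves the base-stable enol ether and skipped diene untouched, and the cold, mild acidification should avoid hydrolysis of the enol ether.

Step 11
Reactants: 16
Product: 18 2-diazo-1-[(4S,5S)-3-[(1Z)-2-methoxypenta-1,4-dien-1-yl]-4-methyl-5-(3,4,5-trimethoxyphenyl)-4,5-dihydrofuran-2-yl]ethan-1-one, via mixed anhydride 17 (not isolated)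
Conditions: i-BuOCOCl, N-methylmorpholine, THF, −20 °C; then CH2N2, Et2O, 0 °C
Reagents that add atoms: diazomethane (C=[N+]=[N-])
Why: Acylation of diazomethane by the mixed carbonic anhydride (first stage of an Arndt–Eistert sequence) is neutral and should tolerate the acid-sensitive enol ether.

Step 12
Reactants: 18
Product: 20 (2S,3S,5R)-5-methoxy-3-methyl-5-(prop-2-en-1-yl)-2-(3,4,5-trimethoxyphenyl)-2,3-dihydro-1-benzofuran-6(5H)-one, via dienylketene 19 (not isolated)
Conditions: hν (450 nm LEDs), degassed toluene (0.005 M), −40 °C; then 20 °C in the dark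
Reagents that add atoms: none
Why: Visible-light excitation of the s-Z diazo ketone should give a Wolff rearrangement (loss of N2 with 1,2-shift of the dihydrofuran-2-yl group) to dienylketene 19, in which ketene carbon C6 and enol ether carbon C5 are held cis across the ring bond C7a=C3a, and 19 then closes thermally by a 6π disrotatory electrocyclisation that forms C5–C6. The closest known reaction types are the photochemical Wolff rearrangement of α,β-unsaturated diazo ketones to vinylketenes and the thermal reclosure of the dienylketenes formed on photochemical ring opening of 6,6-disubstituted cyclohexa-2,4-dienones. The six-membered ring closes in the 6π electrocyclic mode (one σ bond, C5–C6), and because C5 carries no hydrogen the dienone cannot tautomerise to a phenol. The new stereocentre C5 follows from the (Z)-enol ether geometry (OMe inside, allyl outside) together with the helical sense of the triene, which the C3 methyl group sets by allylic strain: C4–H turns toward the C3–H face, C5 rises on the methyl face, and the ketene bonds to its lower lobe, so OMe should end syn and allyl anti to the C3 methyl as in the (5R) target; this bias is expected to be moderate and any C5 epimer would be removed by chromatography. The step needs Wolff rearrangement to win over carbene addition to the alkenes and no photochemical reopening of the product, which the conjugated s-Z diazo ketone, the low temperature and 450 nm light (absorbed by the diazo ketone, not by the dienone) should secure.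

**Compound list**

1 | (4S)-4-benzyl-3-propanoyl-1,3-oxazolidin-2-one | CCC(=O)N1[C@@H](Cc2ccccc2)COC1=O | starting material
2 | 3,4,5-trimethoxybenzaldehyde | COc1cc(C=O)cc(OC)c1OC | starting material
3 | (4S)-4-benzyl-3-[(2R,3S)-2-methyl-3-(3,4,5-trimethoxyphenyl)-3-(trimethylsilyloxy)propanoyl]-1,3-oxazolidin-2-one (not isolated) | C[Si](C)(C)O[C@H](c1cc(OC)c(OC)c(OC)c1)[C@H](C(=O)N1[C@@H](Cc2ccccc2)COC1=O)C | intermediate
4 | (4S)-4-benzyl-3-[(2R,3S)-3-hydroxy-2-methyl-3-(3,4,5-trimethoxyphenyl)propanoyl]-1,3-oxazolidin-2-one | O[C@H](c1cc(OC)c(OC)c(OC)c1)[C@H](C(=O)N1[C@@H](Cc2ccccc2)COC1=O)C | intermediate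
5 | (2R,3S)-3-hydroxy-N-methoxy-N,2-dimethyl-3-(3,4,5-trimethoxyphenyl)propanamide | O[C@H](c1cc(OC)c(OC)c(OC)c1)[C@H](C(=O)N(C)OC)C | intermediate
6 | ethyl (4R,5S)-5-hydroxy-4-methyl-3-oxo-5-(3,4,5-trimethoxyphenyl)pentanoate | O[C@H](c1cc(OC)c(OC)c(OC)c1)[C@H](C(=O)CC(=O)OCC)C | intermediate
7 | ethyl (4R,5S)-2-diazo-5-hydroxy-4-methyl-3-oxo-5-(3,4,5-trimethoxyphenyl)pentanoate | O[C@H](c1cc(OC)c(OC)c(OC)c1)[C@H](C(=O)C(=[N+]=[N-])C(=O)OCC)C | intermediate
8 | ethyl (4R,5S)-4-methyl-3-oxo-5-(3,4,5-trimethoxyphenyl)oxolane-2-carboxylate | O1[C@H](c2cc(OC)c(OC)c(OC)c2)[C@@H](C)C(=O)C1C(=O)OCC | intermediate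
9 | ethyl (4R,5S)-4-methyl-5-(3,4,5-trimethoxyphenyl)-3-{[(trifluoromethyl)sulfonyl]oxy}-4,5-dihydrofuran-2-carboxylate | O1[C@H](c2cc(OC)c(OC)c(OC)c2)[C@@H](C)C(OS(=O)(=O)C(F)(F)F)=C1C(=O)OCC | intermediate
10 | pent-1-en-4-yne | C=CCC#C | starting material
11 | ethyl (4S,5S)-4-methyl-3-(pent-4-en-1-yn-1-yl)-5-(3,4,5-trimethoxyphenyl)-4,5-dihydrofuran-2-carboxylate | O1[C@H](c2cc(OC)c(OC)c(OC)c2)[C@@H](C)C(C#CCC=C)=C1C(=O)OCC | intermediate
12 | ethyl (4S,5S)-4-methyl-3-[2-(pyrrolidin-1-yl)penta-1,4-dien-1-yl]-5-(3,4,5-trimethoxyphenyl)-4,5-dihydrofuran-2-carboxylate (not isolated) | O1[C@H](c2cc(OC)c(OC)c(OC)c2)[C@@H](C)C(C=C(N3CCCC3)CC=C)=C1C(=O)OCC | intermediate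
13 | ethyl (4S,5S)-4-methyl-3-(2-oxopent-4-en-1-yl)-5-(3,4,5-trimethoxyphenyl)-4,5-dihydrofuran-2-carboxylate | O1[C@H](c2cc(OC)c(OC)c(OC)c2)[C@@H](C)C(CC(=O)CC=C)=C1C(=O)OCC | intermediate
14 | potassium (1Z)-1-[(4S,5S)-2-(ethoxycarbonyl)-4-methyl-5-(3,4,5-trimethoxyphenyl)-4,5-dihydrofuran-3-yl]penta-1,4-dien-2-olate (not isolated) | O1[C@H](c2cc(OC)c(OC)c(OC)c2)[C@@H](C)C(/C=C(\[O-])CC=C)=C1C(=O)OCC.[K+] | intermediate
15 | ethyl (4S,5S)-3-[(1Z)-2-methoxypenta-1,4-dien-1-yl]-4-methyl-5-(3,4,5-trimethoxyphenyl)-4,5-dihydrofuran-2-carboxylate | O1[C@H](c2cc(OC)c(OC)c(OC)c2)[C@@H](C)C(/C=C(\OC)CC=C)=C1C(=O)OCC | intermediate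
16 | (4S,5S)-3-[(1Z)-2-methoxypenta-1,4-dien-1-yl]-4-methyl-5-(3,4,5-trimethoxyphenyl)-4,5-dihydrofuran-2-carboxylic acid | O1[C@H](c2cc(OC)c(OC)c(OC)c2)[C@@H](C)C(/C=C(\OC)CC=C)=C1C(=O)O | intermediate
17 | mixed anhydride of 16 with 2-methylpropyl hydrogen carbonate (not isolated) | O1[C@H](c2cc(OC)c(OC)c(OC)c2)[C@@H](C)C(/C=C(\OC)CC=C)=C1C(=O)OC(=O)OCC(C)C | intermediate
18 | 2-diazo-1-[(4S,5S)-3-[(1Z)-2-methoxypenta-1,4-dien-1-yl]-4-methyl-5-(3,4,5-trimethoxyphenyl)-4,5-dihydrofuran-2-yl]ethan-1-one | O1[C@H](c2cc(OC)c(OC)c(OC)c2)[C@@H](C)C(/C=C(\OC)CC=C)=C1C(=O)C=[N+]=[N-] | intermediate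
19 | 2-[(4S,5S)-3-[(1Z)-2-methoxypenta-1,4-dien-1-yl]-4-methyl-5-(3,4,5-trimethoxyphenyl)-4,5-dihydrofuran-2-yl]ethen-1-one (dienylketene; not isolated) | O1[C@H](c2cc(OC)c(OC)c(OC)c2)[C@@H](C)C(/C=C(\OC)CC=C)=C1C=C=O | intermediate
20 | (2S,3S,5R)-5-methoxy-3-methyl-5-(prop-2-en-1-yl)-2-(3,4,5-trimethoxyphenyl)-2,3-dihydro-1-benzofuran-6(5H)-one | C=CC[C@@]1(OC)C=C2C(=CC1=O)O[C@H](c1cc(OC)c(OC)c(OC)c1)[C@H]2C | target

**Count and risks**

Total step count: 12. Longest linear sequence: 12 steps (1 and 2 → 20).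

Step 12. What may go wrong: poor facial selectivity in the disrotatory closure. The two helical transition states differ only by a weak allylic interaction with the C3 methyl group, so the C5 epimer could form in comparable amount. Fallback, setting out from 2 and returning at 20: C5 is instead set by suprafacial transfer of the allyl group from C3a, where 1,2-induction by the C3 methyl group is reliable. Aldehyde 2 would be propargylated with the allenylzinc reagent from (R)-but-3-yn-2-yl methanesulfonate (Pd(OAc)2, PPh3, Et2Zn; Marshall anti-propargylation) to (1S,2S)-2-methyl-1-(3,4,5-trimethoxyphenyl)but-3-yn-1-ol F1. Ruthenium-catalysed cycloisomerisation–oxidation of the homopropargylic alcohol should give the lactone (4S,5S)-4-methyl-5-(3,4,5-trimethoxyphenyl)oxolan-2-one F2. Formylation (NaH, HCO2Et) should give (4S,5S)-4-methyl-2-oxo-5-(3,4,5-trimethoxyphenyl)oxolane-3-carbaldehyde F3. Tsuji–Trost C-allylation (Pd(PPh3)4, allyl methyl carbonate) should place the allyl group anti to the 4-methyl group and give (3S,4S,5S)-4-methyl-2-oxo-3-(prop-2-en-1-yl)-5-(3,4,5-trimethoxyphenyl)oxolane-3-carbaldehyde F4. Mukaiyama aldol addition of 1-methoxy-2-(trimethylsilyloxy)prop-1-ene (TMSOTf cat.) to the aldehyde should give (3S,4S,5S)-3-[2-methoxy-3-oxo-1-(trimethylsilyloxy)butyl]-4-methyl-3-(prop-2-en-1-yl)-5-(3,4,5-trimethoxyphenyl)oxolan-2-one F5. The methyl ketone enolate (LiHMDS) would then add to the lactone carbonyl, and acid (TsOH) would remove silanol and water to give the cross-conjugated dienone (2S,3S,3aS)-5-methoxy-3-methyl-3a-(prop-2-en-1-yl)-2-(3,4,5-trimethoxyphenyl)-3,3a-dihydro-1-benzofuran-6(2H)-one F6. Gentle heating (toluene, 100 °C) should bring about the Cope rearrangement of the allyl group from C3a to C5 on the same face and give 20.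

Step 9. What may go wrong: the ambident dienolate may be methylated on carbon (C4 or the ring α-carbon) instead of oxygen, or the enol ether geometry may erode. Fallback, setting out from 13 and returning at 15: no enolate alkylation is used. Ketone 13 would be converted with HC(OMe)3, PPTS and MeOH into the ketal ethyl (4S,5S)-3-(2,2-dimethoxypent-4-en-1-yl)-4-methyl-5-(3,4,5-trimethoxyphenyl)-4,5-dihydrofuran-2-carboxylate F7. TMSOTf and i-Pr2NEt should then remove methanol toward the more acidic, ester-conjugated C4–H and give 15, with the (Z) geometry under thermodynamic control.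

Step 8. What may go wrong: the amine may isomerise the skipped enyne by prototropy faster than it adds, or the acid hydrolysis may move the allyl ketone into conjugation. Fallback, setting out from 11 and returning at 15: the ketone stage is bypassed by direct 1,6-addition of methanol across the alkyne (Me3P cat. or NaOMe cat., MeOH, 0 °C). Protonation of the dienolate at C4 and thermodynamic control of the enol ether geometry should give 15 directly; no new compound arises.

Further compounds
F1 | step 12 | (1S,2S)-2-methyl-1-(3,4,5-trimethoxyphenyl)but-3-yn-1-ol | O[C@H](c1cc(OC)c(OC)c(OC)c1)[C@H](C#C)C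
F2 | step 12 | (4S,5S)-4-methyl-5-(3,4,5-trimethoxyphenyl)oxolan-2-one | O1[C@H](c2cc(OC)c(OC)c(OC)c2)[C@@H](C)CC1=O
F3 | step 12 | (4S,5S)-4-methyl-2-oxo-5-(3,4,5-trimethoxyphenyl)oxolane-3-carbaldehyde | O1[C@H](c2cc(OC)c(OC)c(OC)c2)[C@@H](C)C(C=O)C1=O
F4 | step 12 | (3S,4S,5S)-4-methyl-2-oxo-3-(prop-2-en-1-yl)-5-(3,4,5-trimethoxyphenyl)oxolane-3-carbaldehyde | O1[C@H](c2cc(OC)c(OC)c(OC)c2)[C@@H](C)[C@@](CC=C)(C=O)C1=O
F5 | step 12 | (3S,4S,5S)-3-[2-methoxy-3-oxo-1-(trimethylsilyloxy)butyl]-4-methyl-3-(prop-2-en-1-yl)-5-(3,4,5-trimethoxyphenyl)oxolan-2-one | O1[C@H](c2cc(OC)c(OC)c(OC)c2)[C@@H](C)[C@@](CC=C)(C(O[Si](C)(C)C)C(OC)C(C)=O)C1=O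
F6 | step 12 | (2S,3S,3aS)-5-methoxy-3-methyl-3a-(prop-2-en-1-yl)-2-(3,4,5-trimethoxyphenyl)-3,3a-dihydro-1-benzofuran-6(2H)-one | O1[C@H](c2cc(OC)c(OC)c(OC)c2)[C@@H](C)[C@@]3(CC=C)C=C(OC)C(=O)C=C13
F7 | step 9 | ethyl (4S,5S)-3-(2,2-dimethoxypent-4-en-1-yl)-4-methyl-5-(3,4,5-trimethoxyphenyl)-4,5-dihydrofuran-2-carboxylate | O1[C@H](c2cc(OC)c(OC)c(OC)c2)[C@@H](C)C(CC(OC)(OC)CC=C)=C1C(=O)OCC
F0 | step 8 | none | none
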